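**Plan**
- Retrosynthesis: the two benzyl ethers (on O5 and O2') come off last. Ring C is then cut at C4–C4a (Friedel–Crafts acylation), at O1–C2 (vinylic substitution of an enol triflate by a ring A phenol) and at C2–C3 (Claisen condensation of a ring B benzoate with methyl methoxyacetate).
- Enabling feature: C4a is the only ring A carbon without oxygen and lies between C8a (O1) and C5 (OH). Ring A can therefore come from mirror-symmetric 4,5,6-trimethoxybenzene-1,3-diol, whose single C–H sits between two equivalent hydroxyls, so the acylation has one possible site.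
- Forward: the ring A phenol is made from 1,2,3-trimethoxybenzene (dibromination, double borylation, oxidation, mono-benzylation). The ring B keto ester is made from methyl 2-hydroxy-4-methoxybenzoate (benzylation, Claisen) and converted to its enol triflate. The halves are joined through O1–C2, the ester is saponified, ring C closes at C4a, and both benzyl groups are hydrogenolysed.
- Stereochemistry: the target has no stereocentre. The only stereo element on the way is the E geometry of the tetrasubstituted enol ether (carboxyl cis to aryloxy), expected from triflation of a chelated enolate followed by retentive substitution.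

Key step: step 10

Remark: compounds 10–13 are drawn as E isomers. The geometry is not essential, because this push–pull alkene can equilibrate under the acidic ring-closure conditions. Keto ester 9 is racemic and enolisable, which has no bearing on the target. The second ring A oxygen is carried as a benzyl ether so that it stays a strong ortho donor and cannot be acylated in step 10.

**Route**

Step 1
Reactants: 1 1,2,3-trimethoxybenzene
Product: 2 1,5-dibromo-2,3,4-trimethoxybenzene
Conditions: NBS (2.2 equiv), MeCN, 0 °C → rt
Reagents that add atoms: N-bromosuccinimide, O=C1CCC(=O)N1Br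
Why: Electrophilic aromatic bromination: each in-plane outer methoxy group activates its ortho carbon (C4, then C6), while C5, para to the twisted central methoxy group, is the least activated site, so the 4,6-dibromide should form.

Step 2
Reactants: 2 1,5-dibromo-2,3,4-trimethoxybenzene
Product: 3 2,2'-(4,5,6-trimethoxy-1,3-phenylene)bis(4,4,5,5-tetramethyl-1,3,2-dioxaborolane)
Conditions: B2pin2 (2.6 equiv), Pd(dppf)Cl2 (5 mol %), KOAc, 1,4-dioxane, 90 °C
Reagents that add atoms: bis(pinacolato)diboron, CC1(C)OB(OC1(C)C)B1OC(C)(C)C(C)(C)O1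
Why: Miyaura borylation: oxidative addition of each C–Br bond to palladium, transmetalation with the acetate-activated diboron and reductive elimination give the aryl boronates, and KOAc is too weak a base to trigger Suzuki coupling of product with substrate.

Step 3
Reactants: 3 2,2'-(4,5,6-trimethoxy-1,3-phenylene)bis(4,4,5,5-tetramethyl-1,3,2-dioxaborolane)
Product: 4 4,5,6-trimethoxybenzene-1,3-diol
Conditions: H2O2 (30 % aq), NaOH (aq), THF, 0 °C → rt; then 1 M HCl
Reagents that add atoms: hydrogen peroxide, OO
Why: Oxidation of aryl boronates with alkaline hydrogen peroxide: hydroperoxide adds to boron, the aryl group migrates from boron to oxygen at the same ring carbon, and the borate ester is hydrolysed to the phenol.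

Step 4
Reactants: 4 4,5,6-trimethoxybenzene-1,3-diol
Product: 5 5-(benzyloxy)-2,3,4-trimethoxyphenol
Conditions: BnBr (0.9 equiv), K2CO3 (1.0 equiv), acetone, reflux
Reagents that add atoms: benzyl bromide, BrCc1ccccc1
Why: Williamson ether synthesis under statistical control: the two hydroxyls are equivalent by symmetry, so only one mono-ether can form, and a deficit of benzyl bromide limits the bis-ether while unreacted 4 is recovered.

Step 5
Reactants: 6 methyl 2-hydroxy-4-methoxybenzoate
Product: 7 methyl 2-(benzyloxy)-4-methoxybenzoate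
Conditions: BnBr, K2CO3, DMF, 60 °C
Reagents that add atoms: benzyl bromide, BrCc1ccccc1
Why: Williamson ether synthesis; the hydrogen-bonded salicylate hydroxyl is alkylated cleanly by a benzylic bromide in DMF with carbonate.

Step 6
Reactants: 7 methyl 2-(benzyloxy)-4-methoxybenzoate; 8 methyl methoxyacetate (2.2 equiv)
Product: 9 methyl 3-[2-(benzyloxy)-4-methoxyphenyl]-2-methoxy-3-oxopropanoate (racemic)
Conditions: LiHMDS (3.2 equiv), THF, −78 °C → 0 °C; then 1 M HCl
Reagents that add atoms: none
Why: Crossed Claisen condensation: 7 has no α-hydrogen and can only act as the acyl donor toward the lithium enolate of 8, and deprotonation of the acidic keto ester by the excess base pulls the equilibrium to the product.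

Step 7
Reactants: 9 methyl 3-[2-(benzyloxy)-4-methoxyphenyl]-2-methoxy-3-oxopropanoate
Product: 10 methyl (2E)-3-[2-(benzyloxy)-4-methoxyphenyl]-2-methoxy-3-{[(trifluoromethyl)sulfonyl]oxy}prop-2-enoate
Conditions: NaH, CH2Cl2, 0 °C; Tf2O, −78 °C → 0 °C
Reagents that add atoms: trifluoromethanesulfonic anhydride, O=S(=O)(OS(=O)(=O)C(F)(F)F)C(F)(F)F
Why: O-Sulfonylation of a β-keto ester enolate: the sodium enolate is chelated between the ketone and ester oxygens, so triflation at oxygen should place the triflyloxy group cis to the ester, which is the E isomer.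

Step 8
Reactants: 10 methyl (2E)-3-[2-(benzyloxy)-4-methoxyphenyl]-2-methoxy-3-{[(trifluoromethyl)sulfonyl]oxy}prop-2-enoate; 5 5-(benzyloxy)-2,3,4-trimethoxyphenol (1.1 equiv)
Product: 11 methyl (2E)-3-[2-(benzyloxy)-4-methoxyphenyl]-3-[5-(benzyloxy)-2,3,4-trimethoxyphenoxy]-2-methoxyprop-2-enoate
Conditions: Cs2CO3, MeCN, 0 °C → rt
Reagents that add atoms: none
Why: Nucleophilic vinylic substitution by addition–elimination: the cesium phenoxide of 5 adds to the β-carbon of the acrylate, made electrophilic by the ester and the triflyloxy group, and the ester enolate should expel triflate faster than it rotates, so the carboxyl-cis geometry should be kept.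

Step 9
Reactants: 11 methyl (2E)-3-[2-(benzyloxy)-4-methoxyphenyl]-3-[5-(benzyloxy)-2,3,4-trimethoxyphenoxy]-2-methoxyprop-2-enoate
Product: 12 (2E)-3-[2-(benzyloxy)-4-methoxyphenyl]-3-[5-(benzyloxy)-2,3,4-trimethoxyphenoxy]-2-methoxyprop-2-enoic acid
Conditions: LiOH, THF/MeOH/H2O, 40 °C; then 1 M HCl, 0 °C (pH 3)
Reagents that add atoms: lithium hydroxide, [Li+].[OH-]
Why: Ester saponification by acyl–oxygen cleavage; the benzyl ethers are inert to hydroxide, and the enol ether, a vinylogous carbonate, should survive mild base and the cold, brief acidification.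

Step 10
Reactants: 12 (2E)-3-[2-(benzyloxy)-4-methoxyphenyl]-3-[5-(benzyloxy)-2,3,4-trimethoxyphenoxy]-2-methoxyprop-2-enoic acid
Product: 14 5-(benzyloxy)-2-[2-(benzyloxy)-4-methoxyphenyl]-3,6,7,8-tetramethoxy-4H-chromen-4-one, via mixed trifluoroacetic anhydride 13 (not isolated)
Conditions: TFAA (2 equiv), CH2Cl2, 0 °C → rt; aqueous work-up
Reagents that add atoms: none
Why: TFAA turns acid 12 into mixed anhydride 13, which loses trifluoroacetate to a push–pull stabilised acylium (ketene–oxocarbenium) ion; the single hydrogen-bearing carbon of ring A attacks the acyl carbon, and proton loss from the arenium ion restores the arene and leaves the C4 carbonyl. The closest known reaction is the intramolecular Friedel–Crafts acylation of β-aryloxyacrylic and β-aryloxycinnamic acids to chromones and flavones. Ring C closes as a six-membered ring in a 6-exo-trig mode at the acyl carbon through the new C4–C4a bond, and no stereocentre is formed. The step needs attack on ring A only: its reacting carbon is the sole C–H, ortho to the vinyl ether oxygen and to the benzyloxy group and para to the central methoxy group, whereas C6' of ring B is meta to both of its oxygens, so an indenone is not expected. The E geometry holds the carboxyl group next to the aryloxy ring, and if the alkene isomerises through the cation, C-acylation of the doubly ortho-oxygenated carbon should still outrun participation of the 2'-benzyloxy oxygen. No strong protic or Lewis acid is present, so both benzyl ethers should persist, and early loss of the peri 5-O-benzyl group would be harmless because it is removed in step 11.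

Step 11
Reactants: 14 5-(benzyloxy)-2-[2-(benzyloxy)-4-methoxyphenyl]-3,6,7,8-tetramethoxy-4H-chromen-4-one
Product: 15 5-hydroxy-2-(2-hydroxy-4-methoxyphenyl)-3,6,7,8-tetramethoxy-4H-chromen-4-one (5,2'-dihydroxy-3,6,7,8,4'-pentamethoxyflavone)
Conditions: H2 (1 atm), Pd/C, EtOAc/MeOH, rt
Reagents that add atoms: none
Why: Hydrogenolysis of the two benzyl aryl ethers over palladium on carbon; the methyl ethers are inert and the tetrasubstituted, carbonyl-conjugated C2=C3 bond of the chromone should not be reduced at ambient pressure.

**Compound list**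
1 | 1,2,3-trimethoxybenzene | COc1cccc(OC)c1OC | starting material
2 | 1,5-dibromo-2,3,4-trimethoxybenzene | COc1c(Br)cc(Br)c(OC)c1OC | intermediate
3 | 2,2'-(4,5,6-trimethoxy-1,3-phenylene)bis(4,4,5,5-tetramethyl-1,3,2-dioxaborolane) | COc1c(B2OC(C)(C)C(C)(C)O2)cc(B2OC(C)(C)C(C)(C)O2)c(OC)c1OC | intermediate
4 | 4,5,6-trimethoxybenzene-1,3-diol | COc1c(O)cc(O)c(OC)c1OC | intermediate
5 | 5-(benzyloxy)-2,3,4-trimethoxyphenol | COc1c(O)cc(OCc2ccccc2)c(OC)c1OC | intermediate
6 | methyl 2-hydroxy-4-methoxybenzoate | COc1ccc(C(=O)OC)c(O)c1 | starting material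
7 | methyl 2-(benzyloxy)-4-methoxybenzoate | COc1ccc(C(=O)OC)c(OCc2ccccc2)c1 | intermediate
8 | methyl methoxyacetate | COCC(=O)OC | starting material
9 | methyl 3-[2-(benzyloxy)-4-methoxyphenyl]-2-methoxy-3-oxopropanoate (racemic) | COc1ccc(C(=O)C(OC)C(=O)OC)c(OCc2ccccc2)c1 | intermediate
10 | methyl (2E)-3-[2-(benzyloxy)-4-methoxyphenyl]-2-methoxy-3-{[(trifluoromethyl)sulfonyl]oxy}prop-2-enoate | COc1ccc(/C(OS(=O)(=O)C(F)(F)F)=C(\OC)C(=O)OC)c(OCc2ccccc2)c1 | intermediate
11 | methyl (2E)-3-[2-(benzyloxy)-4-methoxyphenyl]-3-[5-(benzyloxy)-2,3,4-trimethoxyphenoxy]-2-methoxyprop-2-enoate | COc1ccc(/C(Oc2cc(OCc3ccccc3)c(OC)c(OC)c2OC)=C(\OC)C(=O)OC)c(OCc2ccccc2)c1 | intermediate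
12 | (2E)-3-[2-(benzyloxy)-4-methoxyphenyl]-3-[5-(benzyloxy)-2,3,4-trimethoxyphenoxy]-2-methoxyprop-2-enoic acid | COc1ccc(/C(Oc2cc(OCc3ccccc3)c(OC)c(OC)c2OC)=C(\OC)C(=O)O)c(OCc2ccccc2)c1 | intermediate
13 | (2E)-3-[2-(benzyloxy)-4-methoxyphenyl]-3-[5-(benzyloxy)-2,3,4-trimethoxyphenoxy]-2-methoxyprop-2-enoic trifluoroacetic anhydride | COc1ccc(/C(Oc2cc(OCc3ccccc3)c(OC)c(OC)c2OC)=C(\OC)C(=O)OC(=O)C(F)(F)F)c(OCc2ccccc2)c1 | intermediate (not isolated)
14 | 5-(benzyloxy)-2-[2-(benzyloxy)-4-methoxyphenyl]-3,6,7,8-tetramethoxy-4H-chromen-4-one | COc1ccc(-c2oc3c(OC)c(OC)c(OC)c(OCc4ccccc4)c3c(=O)c2OC)c(OCc2ccccc2)c1 | intermediate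
15 | 5-hydroxy-2-(2-hydroxy-4-methoxyphenyl)-3,6,7,8-tetramethoxy-4H-chromen-4-one | COc1ccc(-c2oc3c(OC)c(OC)c(OC)c(O)c3c(=O)c2OC)c(O)c1 | target

**Step count**
Total: 11 steps. Longest linear sequence: 8 steps (steps 1–4 and 8–11).

**Steps most likely to fail**

1. Step 8. The phenoxide may attack the sulfur of the triflate (sulfonyl transfer, returning the keto ester enolate) or add too slowly to the hindered, donor-substituted β-carbon. The fallback sets out from 10 and 5 and comes back at 11. It replaces addition–elimination at carbon by a cross-coupling: Pd2(dba)3, 2-(di-tert-butylphosphino)biphenyl, K3PO4, toluene, 90 °C. Zerovalent palladium inserts into the vinyl C–OTf bond and the aryloxide is delivered by reductive elimination, so bond formation no longer depends on the electrophilicity of the β-carbon. This coupling of enol triflates with phenols is known chemistry and makes no compound outside the list (F0).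

2. Step 10. The acyl cation may be intercepted by the 2'-benzyloxy oxygen with loss of the benzyl group (lactonisation towards a coumarin). Alternatively the closure may stall, so that stronger acid becomes necessary and the benzyl ethers are lost before the ring forms. The fallback sets out from 4 and 7, comes back at 15, and builds ring C from the ketone side.
 - Diol 4 would be C-acylated at its only free ring carbon with methoxyacetic acid in BF3·OEt2 (80 °C) to give 1-(2,6-dihydroxy-3,4,5-trimethoxyphenyl)-2-methoxyethan-1-one F1.
 - Ester 7 would be saponified (LiOH) to 2-(benzyloxy)-4-methoxybenzoic acid F2 and converted with oxalyl chloride and catalytic DMF into 2-(benzyloxy)-4-methoxybenzoyl chloride F3.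
 - The lithium polyanion of F1 (LiHMDS, 4 equiv, THF, −78 °C) would be C-acylated by F3 to 1-[2-(benzyloxy)-4-methoxyphenyl]-3-(2,6-dihydroxy-3,4,5-trimethoxyphenyl)-2-methoxypropane-1,3-dione F4, the diketone of a Baker–Venkataraman-type flavone synthesis.
 - Cyclodehydration (NaOAc, AcOH, 100 °C) should give 2-[2-(benzyloxy)-4-methoxyphenyl]-5-hydroxy-3,6,7,8-tetramethoxy-4H-chromen-4-one F5, and hydrogenolysis (H2, Pd/C) then gives 15.

3. Step 6. Self-condensation of the methoxyacetate enolate may outrun acylation by the hindered, electron-rich benzoate. The fallback sets out from 7 and comes back at 9, using an aldol addition followed by oxidation in place of the ester condensation.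
 - Ester 7 would be reduced with LiAlH4 to [2-(benzyloxy)-4-methoxyphenyl]methanol F6 and oxidised with MnO2 to 2-(benzyloxy)-4-methoxybenzaldehyde F7.
 - The lithium enolate of 8 (LDA, THF, −78 °C) would add to F7 to give methyl 3-[2-(benzyloxy)-4-methoxyphenyl]-3-hydroxy-2-methoxypropanoate F8 as a mixture of diastereomers, which is of no consequence.
 - Oxidation with Dess–Martin periodinane would give 9.

**Further compounds**
F0 | step 8 | none | none
F1 | step 10 | 1-(2,6-dihydroxy-3,4,5-trimethoxyphenyl)-2-methoxyethan-1-one | COCC(=O)c1c(O)c(OC)c(OC)c(OC)c1O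
F2 | step 10 | 2-(benzyloxy)-4-methoxybenzoic acid | COc1ccc(C(=O)O)c(OCc2ccccc2)c1
F3 | step 10 | 2-(benzyloxy)-4-methoxybenzoyl chloride | COc1ccc(C(=O)Cl)c(OCc2ccccc2)c1
F4 | step 10 | 1-[2-(benzyloxy)-4-methoxyphenyl]-3-(2,6-dihydroxy-3,4,5-trimethoxyphenyl)-2-methoxypropane-1,3-dione | COc1ccc(C(=O)C(OC)C(=O)c2c(O)c(OC)c(OC)c(OC)c2O)c(OCc2ccccc2)c1
F5 | step 10 | 2-[2-(benzyloxy)-4-methoxyphenyl]-5-hydroxy-3,6,7,8-tetramethoxy-4H-chromen-4-one | COc1ccc(-c2oc3c(OC)c(OC)c(OC)c(O)c3c(=O)c2OC)c(OCc2ccccc2)c1
F6 | step 6 | [2-(benzyloxy)-4-methoxyphenyl]methanol | COc1ccc(CO)c(OCc2ccccc2)c1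
F7 | step 6 | 2-(benzyloxy)-4-methoxybenzaldehyde | COc1ccc(C=O)c(OCc2ccccc2)c1
F8 | step 6 | methyl 3-[2-(benzyloxy)-4-methoxyphenyl]-3-hydroxy-2-methoxypropanoate (mixture of diastereomers) | COc1ccc(C(O)C(OC)C(=O)OC)c(OCc2ccccc2)c1
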